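## Retrosynthetic overview
1. Bromophycolide S ⇐ TBS removal ⇐ bromonium-initiated 6-endo cyclization of the 19-membered E,E-diene epoxy-macrolide **26**. The C6 bromide, the C7 quaternary centre, C2 and the exocyclic methylene form in this one step.
2. **26** ⇐ ring-closing metathesis (C6=C7) of diene ester **25**.
3. **25** ⇐ Yamaguchi esterification of aryl acid **24** (aryl + C1–C6; 18 heavy atoms excluding TBS) with epoxy-bromohydrin alcohol **13** (C7–C17; 17 heavy atoms).
4. **24** comes from Negishi coupling of a benzylzinc (from **22**) with vinyl iodide **17**, then Br→CO2H. **13** comes from 5-hexen-2-one by Shi epoxidation, bromide opening, Sharpless AE and methallyl coupling.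
5. Ring order: arene (starting material), epoxide and bromohydrin (in **13**), ester, macrocycle (RCM), cyclohexane (last).

Assumptions: the facial selectivity of the Shi ketone and the Sharpless ligand is taken from the standard models (L-(+)-DET gives the (2S,3S)-epoxide). The macrocycle's existing stereocentres are assumed to bias the face of the final bromination.

## Route

**Step 1**
Reactants: **1** hex-5-en-2-one; **2** 2-methylbut-2-ene
Product: **3** 6-methylhept-5-en-2-one
Conditions: Grubbs II (3 mol%), CH2Cl2, 40 °C, **2** in excess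
Reagents that add atoms: none
Why: Cross-metathesis of a terminal alkene with a trisubstituted alkene installs the prenyl terminus (C14=C15Me2), with loss of propene. The gem-dimethyl group means there is no E/Z issue.

**Step 2**
Reactants: **3**
Product: **4** ethyl (2E)-3,7-dimethylocta-2,6-dienoate
Conditions: (EtO)2P(O)CH2CO2Et, NaH, THF, 0 °C→rt; E isomer separated by chromatography
Reagents that add atoms: triethyl phosphonoacetate, CCOC(=O)CP(=O)(OCC)OCC
Why: Horner–Wadsworth–Emmons olefination of the methyl ketone gives mainly the E-enoate, which fixes C10=C11 as E and so leads to the trans epoxide later.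

**Step 3**
Reactants: **4**
Product: **5** ethyl (2E,6S)-6,7-epoxy-3,7-dimethyloct-2-enoate
Conditions: L-sorbose-derived (ent-Shi) ketone (30 mol%), Oxone, K2CO3, Bu4NHSO4, MeCN/DMM/aq. EDTA, pH 10.5, 0 °C
Reagents that add atoms: Oxone (KHSO5), [K+].OOS(=O)(=O)[O-] (adds O)
Why: Shi dioxirane epoxidation touches only the electron-rich C14=C15 alkene because the enoate is inert, and the spiro transition state sets (S)-C14.

**Step 4**
Reactants: **5**
Product: **6** ethyl (2E,6S)-7-bromo-6-hydroxy-3,7-dimethyloct-2-enoate
Conditions: MgBr2·OEt2, Et2O, 0 °C→rt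
Reagents that add atoms: magnesium bromide, [Br-].[Br-].[Mg+2]
Why: Lewis-acid-assisted SN1-like opening puts bromide on the tertiary carbon, which carries two identical methyls. The C14–O bond is not touched, so (S) is retained.

**Step 5**
Reactants: **6**
Product: **7** ethyl (2E,6S)-7-bromo-3,7-dimethyl-6-(triethylsilyloxy)oct-2-enoate
Conditions: TESOTf, 2,6-lutidine, CH2Cl2, −78 °C
Reagents that add atoms: TESOTf, CC[Si](CC)(CC)OS(=O)(=O)C(F)(F)F (adds SiEt3)
Why: Silylation prevents re-closure of the bromohydrin to the epoxide in the following steps.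

**Step 6**
Reactants: **7**
Product: **8** (2E,6S)-7-bromo-3,7-dimethyl-6-(triethylsilyloxy)oct-2-en-1-ol
Conditions: DIBAL-H (2.3 equiv), CH2Cl2, −78 °C
Reagents that add atoms: none (hydride)
Why: Chemoselective 1,2-reduction of the ester to the allylic alcohol needed for directed epoxidation. The tertiary bromide and the TES ether are untouched, and no stereocentre is affected.

**Step 7**
Reactants: **8**
Product: **9** [(2S,3S)-3-[(3S)-4-bromo-4-methyl-3-(triethylsilyloxy)pentyl]-3-methyloxiran-2-yl]methanol
Conditions: Ti(OiPr)4 (10 mol%), L-(+)-DET (12 mol%), TBHP, 4 Å MS, CH2Cl2, −20 °C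
Reagents that add atoms: tert-butyl hydroperoxide, CC(C)(C)OO (adds O)
Why: Sharpless asymmetric epoxidation of the E-allylic alcohol with L-(+)-DET sets trans-(10S,11S) by reagent control; the remote C14 centre does not compete.

**Step 8**
Reactants: **9**
Product: **10** the corresponding primary tosylate
Conditions: TsCl, Et3N, DMAP (cat.), CH2Cl2, 0 °C
Reagents that add atoms: p-toluenesulfonyl chloride, Cc1ccc(cc1)S(=O)(=O)Cl (adds Ts)
Why: This activates C9 for SN2 displacement and leaves every stereocentre untouched.

**Step 9**
Reactants: **10**; **11** 2-methylallylmagnesium chloride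
Product: **12** (2S,3S)-epoxide carrying the 3-methylbut-3-enyl chain, C14-OTES retained
Conditions: **11** added to **10**, CuI (10 mol%), THF, −30→0 °C
Reagents that add atoms: none beyond **11**
Why: Copper-catalysed SN2 displacement at the primary sulfonate forms the C8–C9 bond and installs the C7 1,1-disubstituted alkene. The symmetric methallyl group has no α/γ issue, and the hindered trisubstituted epoxide survives.

**Step 10**
Reactants: **12**
Product: **13** (3S)-4-bromo-4-methyl-1-[(2S,3S)-2-methyl-3-(3-methylbut-3-en-1-yl)oxiran-2-yl]pentan-3-ol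
Conditions: TBAF/AcOH (1:1), THF, 0 °C
Reagents that add atoms: none
Why: Buffered fluoride removes the TES group under near-neutral conditions, so the epoxide is not opened by the free C14–OH and the bromohydrin does not close to an epoxide.

**Step 11**
Reactants: **14** pent-4-yn-1-ol
Product: **15** (5E)-6-iodo-5-methylhex-5-en-1-ol
Conditions: Me3Al, Cp2ZrCl2 (cat.), ClCH2CH2Cl, 25 °C; then I2, THF, −30 °C
Reagents that add atoms: trimethylaluminium, C[Al](C)C; iodine, II
Why: Negishi carboalumination adds Me and Al syn across the terminal alkyne; iodinolysis with retention gives the E-trisubstituted vinyl iodide (C4 trans to I).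

**Step 12**
Reactants: **15**
Product: **16** (E)-6-iodo-5-methylhex-5-enal
Conditions: Dess–Martin periodinane, NaHCO3, CH2Cl2, 25 °C
Reagents that add atoms: none
Why: Mild oxidation of the primary alcohol to the aldehyde, with the vinyl iodide untouched.

**Step 13**
Reactants: **16**
Product: **17** (E)-1-iodo-2-methylhexa-1,5-diene
Conditions: Ph3P=CH2 (from Ph3PCH3Br, KOtBu), THF, 0 °C→rt
Reagents that add atoms: methylenetriphenylphosphorane, C=P(c1ccccc1)(c1ccccc1)c1ccccc1 (adds CH2)
Why: Wittig methylenation gives the terminal alkene that will later be the C6 RCM partner.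

**Step 14**
Reactants: **18** 4-bromophenol
Product: **19** 5-bromo-2-hydroxybenzaldehyde
Conditions: MgCl2, Et3N, (CH2O)n, MeCN, reflux
Reagents that add atoms: paraformaldehyde, C=O (adds CHO)
Why: Magnesium-phenoxide-directed ortho-formylation goes to the only free ortho position.

**Step 15**
Reactants: **19**
Product: **20** 5-bromo-2-(tert-butyldimethylsilyloxy)benzaldehyde
Conditions: TBSCl, imidazole, DMF, 25 °C
Reagents that add atoms: TBSCl, C[Si](C)(Cl)C(C)(C)C (adds TBS)
Why: The phenol is masked as a silyl ether, which survives RCM and the Br+ step and is removed at the end.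

**Step 16**
Reactants: **20**
Product: **21** [5-bromo-2-(TBSO)phenyl]methanol
Conditions: NaBH4, MeOH, 0 °C
Reagents that add atoms: none
Why: Chemoselective reduction of the aldehyde to the benzylic alcohol.

**Step 17**
Reactants: **21**
Product: **22** 4-bromo-2-(bromomethyl)-1-(TBSO)benzene
Conditions: CBr4, PPh3, CH2Cl2, 0 °C
Reagents that add atoms: carbon tetrabromide, BrC(Br)(Br)Br (adds Br)
Why: Appel bromination under non-acidic conditions keeps the aryl silyl ether intact.

**Step 18**
Reactants: **22**; **17**
Product: **23** tert-butyl{4-bromo-2-[(2E)-3-methylhepta-2,6-dien-1-yl]phenoxy}dimethylsilane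
Conditions: Zn dust, LiCl, TMSCl (cat.), THF, 25 °C (benzylzinc formation); then **17**, Pd(PPh3)4 (5 mol%), THF, 25 °C
Reagents that add atoms: none (Zn is lost)
Why: Negishi sp3–sp2 coupling at the far more reactive vinyl iodide, with retention of E geometry. The aryl bromide and the terminal alkene are spectators.

**Step 19**
Reactants: **23**
Product: **24** 4-(TBSO)-3-[(2E)-3-methylhepta-2,6-dien-1-yl]benzoic acid
Conditions: t-BuLi (2.1 equiv), THF, −78 °C; then CO2 (g), −78→25 °C; pH 4 work-up
Reagents that add atoms: carbon dioxide, O=C=O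
Why: Bromine–lithium exchange at the aryl bromide, then carboxylation. This is the only carbon electrophile that fits, and the alkenes and the aryl silyl ether are stable at −78 °C.

**Step 20**
Reactants: **24**; **13**
Product: **25** diene ester (aryl ester of the C14-OH)
Conditions: 2,4,6-Cl3C6H2COCl, Et3N, THF, 25 °C; then **13**, DMAP, toluene, 25→50 °C
Reagents that add atoms: none (the trichlorobenzoyl group is lost)
Why: Yamaguchi esterification joins the two fragments under mildly basic conditions that leave the epoxide and tertiary bromide intact. C14 is not epimerizable.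

**Step 21**
Reactants: **25**
Product: **26** 19-membered (2E,6E)-diene epoxy-macrolide
Conditions: Hoveyda–Grubbs II (10 mol%), toluene, 2 mM, 80 °C, ethylene vented; E isomer isolated
Reagents that add atoms: none
Why: Macro ring-closing metathesis between the C6 terminal alkene and the C7 1,1-disubstituted alkene forms the trisubstituted C6=C7 bond, E-favoured in a large ring. Epoxide, bromide, ester and OTBS are tolerated.

**Step 22**
Reactants: **26**
Product: **27** TBS-protected bromophycolide S
Conditions: BDSB (1.2 equiv), 2,6-di-tert-butyl-4-methylpyridine (2.5 equiv), CH2Cl2, −78→−40 °C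
Reagents that add atoms: bromodiethylsulfonium bromopentachloroantimonate, CC[S+](Br)CC.Cl[Sb-](Cl)(Cl)(Cl)(Cl)Br (adds Br)
Why: Br+ adds to C6=C7, and C2=C3 attacks C7 anti to the bromonium through a chair transition state. The all-E diene gives (2R*,6S*,7S*) relative configuration, with Br equatorial and Me axial. Loss of a proton from the C3 methyl gives the exocyclic methylene. Macrocycle conformation is assumed to choose the face that gives the natural absolute configuration.

**Step 23**
Reactants: **27**
Product: **28** bromophycolide S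
Conditions: TBAF/AcOH (1:1), THF, 0 °C
Reagents that add atoms: none
Why: Buffered fluoride cleaves the aryl silyl ether without basic conditions that could eliminate the tertiary bromide or open the epoxide.

## Compound list
1 | hex-5-en-2-one | C=CCCC(C)=O | starting material
2 | 2-methylbut-2-ene | CC=C(C)C | starting material
3 | 6-methylhept-5-en-2-one | CC(=O)CCC=C(C)C | intermediate
4 | ethyl (2E)-3,7-dimethylocta-2,6-dienoate | CCOC(=O)/C=C(\C)CCC=C(C)C | intermediate
5 | ethyl (2E,6S)-6,7-epoxygeranate | CCOC(=O)/C=C(\C)CC[C@@H]1OC1(C)C | intermediate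
6 | ethyl (2E,6S)-7-bromo-6-hydroxy-3,7-dimethyloct-2-enoate | CCOC(=O)/C=C(\C)CC[C@@H](C(C)(C)Br)O | intermediate
7 | C14-TES ether of 6 | CCOC(=O)/C=C(\C)CC[C@@H](C(C)(C)Br)O[Si](CC)(CC)CC | intermediate
8 | (2E,6S)-allylic alcohol | OC/C=C(\C)CC[C@@H](C(C)(C)Br)O[Si](CC)(CC)CC | intermediate
9 | (10S,11S)-epoxy alcohol | OC[C@@H]1O[C@@]1(C)CC[C@@H](C(C)(C)Br)O[Si](CC)(CC)CC | intermediate
10 | primary tosylate of 9 | Cc1ccc(cc1)S(=O)(=O)OC[C@@H]1O[C@@]1(C)CC[C@@H](C(C)(C)Br)O[Si](CC)(CC)CC | intermediate
11 | 2-methylallylmagnesium chloride | C=C(C)C[Mg]Cl | starting material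
12 | epoxide with 3-methylbut-3-enyl chain, OTES | C=C(C)CC[C@@H]1O[C@@]1(C)CC[C@@H](C(C)(C)Br)O[Si](CC)(CC)CC | intermediate
13 | epoxy-bromohydrin alcohol | C=C(C)CC[C@@H]1O[C@@]1(C)CC[C@@H](C(C)(C)Br)O | intermediate
14 | pent-4-yn-1-ol | C#CCCCO | starting material
15 | (5E)-6-iodo-5-methylhex-5-en-1-ol | I/C=C(\C)CCCO | intermediate
16 | (5E)-6-iodo-5-methylhex-5-enal | I/C=C(\C)CCC=O | intermediate
17 | (E)-1-iodo-2-methylhexa-1,5-diene | I/C=C(\C)CCC=C | intermediate
18 | 4-bromophenol | Oc1ccc(Br)cc1 | starting material
19 | 5-bromo-2-hydroxybenzaldehyde | O=Cc1cc(Br)ccc1O | intermediate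
20 | 5-bromo-2-(TBSO)benzaldehyde | O=Cc1cc(Br)ccc1O[Si](C)(C)C(C)(C)C | intermediate
21 | [5-bromo-2-(TBSO)phenyl]methanol | OCc1cc(Br)ccc1O[Si](C)(C)C(C)(C)C | intermediate
22 | 4-bromo-2-(bromomethyl)-1-(TBSO)benzene | BrCc1cc(Br)ccc1O[Si](C)(C)C(C)(C)C | intermediate
23 | aryl bromide diene | C=CCC/C(C)=C/Cc1cc(Br)ccc1O[Si](C)(C)C(C)(C)C | intermediate
24 | 4-(TBSO)-3-[(2E)-3-methylhepta-2,6-dienyl]benzoic acid | C=CCC/C(C)=C/Cc1cc(C(=O)O)ccc1O[Si](C)(C)C(C)(C)C | intermediate
25 | diene ester | C=C(C)CC[C@@H]1O[C@@]1(C)CC[C@@H](C(C)(C)Br)OC(=O)c1ccc(O[Si](C)(C)C(C)(C)C)c(c1)C/C=C(\C)CCC=C | intermediate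
26 | 19-membered macrolide | O=C1c2ccc(O[Si](C)(C)C(C)(C)C)c(c2)C/C=C(\C)CC/C=C(\C)CC[C@@H]2O[C@@]2(C)CC[C@@H](C(C)(C)Br)O1 | intermediate
27 | TBS-protected bromophycolide S | C=C1CC[C@H](Br)[C@@]2(C)CC[C@@H]3O[C@@]3(C)CC[C@@H](C(C)(C)Br)OC(=O)c3ccc(O[Si](C)(C)C(C)(C)C)c(c3)C[C@H]12 | intermediate
28 | bromophycolide S | C=C1CC[C@H](Br)[C@@]2(C)CC[C@@H]3O[C@@]3(C)CC[C@@H](C(C)(C)Br)OC(=O)c3ccc(O)c(c3)C[C@H]12 | target

## Totals
Total steps: 23. Longest linear sequence: 14 (steps 1–10, then 20–23).

## Three steps most likely to fail
1. **Step 22 (bromonium cyclization).** The risks are the wrong macrocycle face, epoxide oxygen capturing the bromonium to give a bromo-THF, and bromination of the arene.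
   Fallback: invert the ring order. Run an enantioselective halocyclization of an acyclic aryl-diene acid with a chiral Lewis-base/NBS system, then esterify with **13** and close the macrocycle by RCM.
2. **Step 21 (macro-RCM).** Yield, oligomerization, or a poor E/Z ratio at C6=C7 are the concerns.
   Fallback: make C6=C7 stereospecifically by Negishi coupling of a carboalumination-derived vinyl iodide with an alkylzinc. Then close the ring by Yamaguchi macrolactonization of the seco-acid.
3. **Step 9 (Cu-catalysed methallyl displacement on epoxy tosylate 10).** The Grignard may attack the tertiary bromide or open an epoxide.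
   Fallback: convert allylic alcohol **8** to the allylic bromide and couple it with a methallyl nucleophile first. Then install the C10–C11 epoxide with the ent-Shi catalyst on the diene instead of the directed AE.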